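**Retrosynthetic overview**
1. Rings B and C are both opened in one operation. Ring B is cut at O–C10 and C1–C1′ (inverse-demand hetero-Diels–Alder) and ring C at C3–C4 (intramolecular alkyl–alkenyl Negishi coupling). This leaves an acyclic C15 diiodide, isovaleraldehyde and 2,4,6-trihydroxyisophthalaldehyde.
2. The E-homoallylic iodide end (C10=C1–C2–C3–I) comes from Julia rearrangement of a cyclopropyl carbinol, made from a methyl ketone and c-PrMgBr. The Z-alkenyl iodide end (C5=C4(Me)–I) comes from Stork–Zhao olefination of an aldehyde.
3. The C11 tertiary alcohol comes from Mukaiyama hydration of an isopropenyl group.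
4. The keto aldehyde comes from periodate cleavage of (+)-limonene 1,2-oxide, which supplies C7 (R), the only stereocentre carried in.
5. Forward ring order: ring A is bought, ring C (ten-membered) closes first and ring B (pyran) second, both in the last operation. C1, C10 and C1′ are set there.

Assumption: the ring alkene is taken as Z, exactly as the SMILES encodes it. Germacrane numbering is used throughout: C1–C10 ring, C11 carbinol carbon, C14 methyl on C10, C15 methyl on C4, C1′ benzylic carbon.

Step 1
Reactants: 1 (+)-limonene 1,2-oxide (4R, commercial cis/trans mixture)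
Product: 3 (3R)-6-oxo-3-(prop-1-en-2-yl)heptanal, via limonene-1,2-diol 2 (not isolated)
Conditions: H5IO6 (1.1 equiv), THF–H2O 4:1, 0 °C to rt
Reagents that add atoms: water, O
Why: Acid-promoted epoxide hydrolysis followed by Malaprade periodate glycol cleavage in the same flask opens the six-membered ring between C5 and C10 to the aldehyde and the methyl ketone, leaves the isopropenyl group alone, and carries the single stereocentre (future C7, R) over unchanged from the chiral pool.

Step 2
Reactants: 3 (3R)-6-oxo-3-(prop-1-en-2-yl)heptanal
Product: 4 (5R,7Z)-8-iodo-5-(prop-1-en-2-yl)non-7-en-2-one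
Conditions: EtPPh3I, n-BuLi, THF, 0 °C; I2, −78 °C; NaHMDS, −20 °C; then 3, −78 °C
Reagents that add atoms: ethyltriphenylphosphonium iodide, CC[P+](c1ccccc1)(c1ccccc1)c1ccccc1.[I-]; iodine, II
Why: Stork–Zhao iodo-Wittig olefination: the unstabilised alpha-iodo ylide attacks only the aldehyde at −78 °C and collapses through the kinetically preferred cis-oxaphosphetane to the alkenyl iodide that has iodine cis to the chain (Z, usually better than 10:1), which fixes the Z geometry of the future C4=C5 ring alkene because the later palladium coupling is stereoretentive, while C7 is not touched.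

Step 3
Reactants: 4 (5R,7Z)-8-iodo-5-(prop-1-en-2-yl)non-7-en-2-one
Product: 5 (5R,7Z)-5-(2-hydroxypropan-2-yl)-8-iodonon-7-en-2-one
Conditions: Mn(dpm)3 (5 mol %), PhSiH3 (2.2 equiv), O2 (1 atm), i-PrOH, 0 °C to rt
Reagents that add atoms: dioxygen, O=O
Why: Mukaiyama hydration by metal-hydride hydrogen-atom transfer is Markovnikov-selective and far faster for the 1,1-disubstituted alkene than for the electron-poor iodoalkene, so the tertiary radical forms only at C11, is captured by O2 and is reduced to the alcohol, with no stereocentre made or disturbed.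

Step 4
Reactants: 5 (5R,7Z)-5-(2-hydroxypropan-2-yl)-8-iodonon-7-en-2-one
Product: 6 (3R,6RS)-6-cyclopropyl-3-[(2Z)-3-iodobut-2-en-1-yl]-2-methylheptane-2,6-diol
Conditions: c-PrMgBr (2.5 equiv), THF, −78 to 0 °C; then H2O
Reagents that add atoms: cyclopropylmagnesium bromide, Br[Mg]C1CC1
Why: Grignard 1,2-addition to the methyl ketone after the first equivalent has deprotonated the C11 hydroxyl; the new carbinol centre at C10 forms as a mixture that is irrelevant because it becomes sp2 in step 5, and the unactivated alkenyl iodide does not undergo halogen–magnesium exchange below 0 °C.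

Step 5
Reactants: 6 (3R,6RS)-6-cyclopropyl-3-[(2Z)-3-iodobut-2-en-1-yl]-2-methylheptane-2,6-diol
Product: 7 (3R,6E)-9-iodo-3-[(2Z)-3-iodobut-2-en-1-yl]-2,6-dimethylnon-6-en-2-ol
Conditions: MgI2 (anhydrous, 3 equiv), Et2O–toluene 1:1, 45 °C
Reagents that add atoms: magnesium iodide, [Mg+2].[I-].[I-]
Why: Julia olefin synthesis (cyclopropylcarbinyl-to-homoallyl rearrangement): MgI2 ionises only the cyclopropyl-stabilised tertiary carbinol, iodide opens the three-membered ring at a CH2 group, and the bisected cation that turns the long chain away from the breaking bond gives the E trisubstituted C1=C10 alkene (about 4:1 expected, minor Z isomer removed on AgNO3-impregnated silica), while any cyclic ether formed by capture of the cation by the C11 hydroxyl re-ionises under the same conditions and the plain tertiary alcohol survives.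

Step 6
Reactants: 7 (3R,6E)-9-iodo-3-[(2Z)-3-iodobut-2-en-1-yl]-2,6-dimethylnon-6-en-2-ol; 8 isovaleraldehyde; 9 2,4,6-trihydroxybenzene-1,3-dicarbaldehyde
Product: 13 target CNP0570248.1 (1S,7R,10R,1′S,4Z), via alkylzinc iodide 10 (not isolated), via (4Z,1(10)E)-hedycaryol 11 (not isolated), via ortho-quinone methide 12 (not isolated)
Conditions: 7 added over 8 h to Zn dust, TMEDA, PdCl2(Amphos)2 (5 mol %), THF, 40 °C (final 2 mM); cannula-filter from Zn, concentrate at 0 °C to 0.1 M; add 8, 9, NaOAc, AcOH, 60 °C
Reagents that add atoms: none
Why: Proposed new method: zinc inserts only into the primary C3–I bond and the alkylzinc iodide is consumed as it forms by an intramolecular, stereoretentive Negishi coupling with the Z-alkenyl iodide under pseudo-high dilution (closest known chemistry: zinc-mediated in situ alkyl–alkenyl Negishi couplings that tolerate protic groups, and alkyl–alkenyl palladium couplings that close nine- to twelve-membered carbocycles), which gives ring C with its Z and E alkenes intact, after which the strained E alkene alone is trapped by the ortho-quinone methide from a Knoevenagel condensation of 8 and 9 in an inverse-demand hetero-Diels–Alder reaction that closes ring B, is suprafacial (E alkene gives C14 methyl trans to H-1), joins O to the tertiary C10 and C1′ to C1, can reach the alkene only from the ring periphery in the conformer that keeps the C7 side chain pseudo-equatorial and C14 on the same face (sets 1S and 10R relative to 7R), and puts H-1 rather than C2 under the diene of the E-configured quinone methide (sets 1′S).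

**Compound list**
1 | (4R)-1-methyl-4-(prop-1-en-2-yl)-7-oxabicyclo[4.1.0]heptane, (+)-limonene 1,2-oxide, cis/trans mixture | CC12OC1C[C@@H](CC2)C(C)=C | starting material
2 | (4R)-1-methyl-4-(prop-1-en-2-yl)cyclohexane-1,2-diol, limonene-1,2-diol | CC1(O)C(O)C[C@@H](CC1)C(C)=C | intermediate
3 | (3R)-6-oxo-3-(prop-1-en-2-yl)heptanal | O=CC[C@H](C(C)=C)CCC(C)=O | intermediate
4 | (5R,7Z)-8-iodo-5-(prop-1-en-2-yl)non-7-en-2-one | C/C(I)=C/C[C@H](C(C)=C)CCC(C)=O | intermediate
5 | (5R,7Z)-5-(2-hydroxypropan-2-yl)-8-iodonon-7-en-2-one | C/C(I)=C/C[C@H](C(C)(C)O)CCC(C)=O | intermediate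
6 | (3R,6RS)-6-cyclopropyl-3-[(2Z)-3-iodobut-2-en-1-yl]-2-methylheptane-2,6-diol | C/C(I)=C/C[C@H](C(C)(C)O)CCC(C)(O)C1CC1 | intermediate
7 | (3R,6E)-9-iodo-3-[(2Z)-3-iodobut-2-en-1-yl]-2,6-dimethylnon-6-en-2-ol | C/C(I)=C/C[C@H](C(C)(C)O)CC/C(C)=C/CCI | intermediate
8 | 3-methylbutanal, isovaleraldehyde | CC(C)CC=O | starting material
9 | 2,4,6-trihydroxybenzene-1,3-dicarbaldehyde, diformylphloroglucinol | O=Cc1c(O)cc(O)c(C=O)c1O | starting material
10 | alkylzinc iodide of 7 (Zn inserted into the primary C3–I bond, Z-alkenyl iodide retained) | C/C(I)=C/C[C@H](C(C)(C)O)CC/C(C)=C/CC[Zn]I | intermediate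
11 | 2-[(1R,3Z,7E)-4,8-dimethylcyclodeca-3,7-dien-1-yl]propan-2-ol, (4Z,1(10)E)-hedycaryol | C/C1=C/C[C@H](C(C)(C)O)CC/C(C)=C/CC1 | intermediate
12 | (5E)-2,4-dihydroxy-5-(3-methylbutylidene)-6-oxocyclohexa-1,3-diene-1,3-dicarbaldehyde, ortho-quinone methide | CC(C)C/C=C1/C(=O)C(C=O)=C(O)C(C=O)=C1O | intermediate
13 | 5,7-dihydroxy-4-isobutyl-2-methylchroman-6,8-dicarbaldehyde whose chroman C2 (=C10, R) and C3 (=C1, S) are bridged trans by C9H2–C8H2–C7H(CMe2OH)(R)–C6H2–C5H=C4(Me)–C3H2–C2H2 with a Z alkene; chroman C4 (=C1′) is S, with isobutyl cis to H-1 | C/C1=C/C[C@H](C(C)(C)O)CC[C@@]2(C)Oc3c(C=O)c(O)c(C=O)c(O)c3[C@@H](CC(C)C)[C@@H]2CC1 | target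

**Total step count:** 6. **Longest linear sequence:** 6 steps (1 to 13).

**Steps most likely to fail**

Step 6 carries the most risk.
- The ten-membered ring may lose out to oligomers, to beta-hydride elimination, or to protonation of the zinc reagent by the free alcohol.
- Compound 11 is acid-sensitive.
- The face selectivity and the endo/exo selectivity of the cycloaddition rest on conformational arguments only.

The fallback inverts the order of ring formation. It sets out from 7 (with 8 and 9) and comes back at 13.
- The Knoevenagel/hetero-Diels–Alder reaction is run on acyclic 7, whose E alkene is its only electron-rich alkene.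
- The two facial diastereomers are separated, and the correctly configured chroman diiodide F1 is kept.
- Its two arms sit trans and gauche on ring B, which pre-organises the closure.
- A nickel-catalysed reductive alkenyl–alkyl coupling then closes ring C to 13 (NiBr2(glyme), 4,4′-di-tert-butyl-2,2′-bipyridine, Mn powder, NaI, DMA, high dilution). This coupling tolerates phenols and aldehydes, and it can no longer scramble an alkene through a homoallyl radical.
- The price is the loss of facial control, about half of the material.

Step 5 is next.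
- The E:Z ratio is only moderate.
- The C10 cation can be intercepted by the C11 hydroxyl or by the iodoalkene.

The fallback avoids the cation altogether and moves the ring closure to C1=C10. It sets out from 5 and comes back at 11.
- Compound 5 is coupled with commercial 2-(1,3-dioxolan-2-yl)ethylzinc bromide (Pd(OAc)2, SPhos, THF) to give the keto acetal F2.
- Hydrolysis (1 M HCl, THF) gives the keto aldehyde F3.
- A McMurry carbonyl coupling closes ring C (TiCl3(DME)1.5, Zn–Cu couple, DME, reflux, slow addition). It gives 11 together with its 1(10)Z isomer.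
- Only the strained 11 reacts when the mixture is taken through the cycloaddition half of step 6.

Step 2 is third.
- The iodo ylide is thermally fragile.
- Yields are often modest.
- The keto aldehyde can undergo aldol reaction with stray base.

The fallback builds the same alkenyl halide by cross-coupling instead of olefination. It sets out from 3 and comes back at 4.
- Ramirez dibromo-olefination of the aldehyde (CBr4, PPh3, CH2Cl2, 0 °C) gives the 1,1-dibromoalkene F4.
- Palladium-catalysed methylation with MeZnCl and PdCl2(DPEphos) replaces selectively the less hindered bromine, the one trans to the chain, and gives the (Z)-alkenyl bromide F5.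
- Copper-catalysed halogen exchange with retention (CuI, N,N′-dimethylethylenediamine, NaI, dioxane, 110 °C) delivers 4.

**Further compounds**
F1 | step 6 | chroman diiodide: 13 with the C3–C4 bond replaced by C3–I and C4–I (1S,7R,10R,1′S,4Z) | C/C(I)=C/C[C@H](C(C)(C)O)CC[C@@]2(C)Oc3c(C=O)c(O)c(C=O)c(O)c3[C@@H](CC(C)C)[C@@H]2CCI
F2 | step 5 | (5R,7Z)-10-(1,3-dioxolan-2-yl)-5-(2-hydroxypropan-2-yl)-8-methyldec-7-en-2-one | C/C(CCC1OCCO1)=C/C[C@H](C(C)(C)O)CCC(C)=O
F3 | step 5 | (4Z,7R)-7-(2-hydroxypropan-2-yl)-4-methyl-10-oxoundec-4-enal | C/C(CCC=O)=C/C[C@H](C(C)(C)O)CCC(C)=O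
F4 | step 2 | (5R)-8,8-dibromo-5-(prop-1-en-2-yl)oct-7-en-2-one | BrC(Br)=CC[C@H](C(C)=C)CCC(C)=O
F5 | step 2 | (5R,7Z)-8-bromo-5-(prop-1-en-2-yl)non-7-en-2-one | C/C(Br)=C/C[C@H](C(C)=C)CCC(C)=O
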